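**Retrosynthetic overview**

1. Labels: ring C1' (carbinol) to C6' (quaternary), C7' = methyl on C2', C8' = CH2O on C6', C9' = methyl on C6', chain C1 (CO2H) to C5. Read from the SMILES, C8' is cis to the dienyl chain and trans to the C1' hydroxyl.
2. Late disconnections: the C8'–O ester (to a silyl-protected (S)-half-ester of 3-hydroxy-3-methylglutaric acid), the C1 acid (from a silyl-protected Z-enynol) and C1'–C5 (acetylide addition to a C1' ketone, then alkyne to E-alkene).
3. The C4' ketone comes from γ-oxidation of a cyclohexenone and is carried as a dioxolane; C8' is carried as a methyl ester and reduced together with the alkyne.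
4. The only carbocycle is made first, in one flask, from methyl 2-methyl-3-oxopentanoate and acrolein: Michael addition forms C5'–C6', aldol condensation forms C2'=C3' (Robinson annulation).
5. Enabling feature: C8'–C6'(C9')–C1'(–C2'–C7') is the skeleton of a 2-methyl-3-oxopentanoate. C6' is its doubly activated α-carbon, and C2' is the only enolisable CH2, lying 1,5 to the aldehyde carbon C3' of the C3'–C4'–C5' acrolein unit. Ring order: cyclohexenone (step 1), temporary dioxolane on C4' (step 3, removed in step 11).

Key step: step 1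

Remark: the quinidine-derived (cupreidine) catalyst is assumed to give the R adduct 3 (if it gives S, its quinine-derived pseudoenantiomer is used with nothing else changed), and pig liver esterase is taken to deliver the (3S) half-ester 13.

**Step 1**
Reactants: 1 methyl 2-methyl-3-oxopentanoate (racemic); 2 acrolein
Product: 4 methyl (1R)-1,3-dimethyl-2-oxocyclohex-3-ene-1-carboxylate, via keto aldehyde Michael adduct 3 (not isolated)
Conditions: 9-O-(9-phenanthryl)cupreidine (10 mol %), CH2Cl2, −24 °C; evaporate; p-TsOH·H2O (20 mol %), toluene, reflux, azeotropic removal of water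
Reagents that add atoms: none
Why: The cupreidine acts as a bifunctional base: its quinuclidine nitrogen deprotonates 1 while the 6'-hydroxyl hydrogen-bonds acrolein, and the ion-paired enolate adds through C6' to the β-carbon of acrolein (Michael addition), forming C5'–C6' and converging the rapidly enolising racemate 1 on one quaternary configuration. After solvent exchange, acid enolises the ethyl ketone toward C2', and this enol adds to the aldehyde carbon C3' in a 6-(enolendo)-exo-trig aldol closure followed by dehydration to the conjugated C2'=C3' enone, the single carbocycle of the target. The closest known reaction type is the Robinson annulation run as a cinchona-alkaloid-catalysed Michael addition of an α-substituted β-keto ester to acrolein followed by acid cyclodehydration. C6' is controlled by the catalyst and, being quaternary, cannot epimerise afterwards. The step needs C- over O-alkylation, mono-addition and a single aldol regiochemistry: the C-alkylated product has no acidic C6'–H left, C6' is blocked as an enol terminus, and the aldehyde α-carbon could only close a four-membered ring, so only the C2' to C3' closure is open.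

**Step 2**
Reactants: 4 methyl (1R)-1,3-dimethyl-2-oxocyclohex-3-ene-1-carboxylate
Product: 5 methyl (1R)-1,3-dimethyl-2,5-dioxocyclohex-3-ene-1-carboxylate
Conditions: Pd(OH)2/C (5 mol %), t-BuOOH (5 equiv), K2CO3 (0.25 equiv), CH2Cl2, 4 °C to rt
Reagents that add atoms: tert-butyl hydroperoxide, CC(C)(C)OO
Why: Allylic γ-C–H oxidation of an α,β-enone to the 1,4-enedione through tert-butylperoxy radical chemistry should occur at C4', the only secondary allylic position, and leaves the quaternary C6' untouched.

**Step 3**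
Reactants: 5 methyl (1R)-1,3-dimethyl-2,5-dioxocyclohex-3-ene-1-carboxylate
Product: 6 methyl (7R)-7,9-dimethyl-8-oxo-1,4-dioxaspiro[4.5]dec-9-ene-7-carboxylate
Conditions: Me3SiOCH2CH2OSiMe3 (1.2 equiv), TMSOTf (5 mol %), CH2Cl2, −78 to −20 °C; pyridine quench
Reagents that add atoms: 1,2-bis(trimethylsilyloxy)ethane, C[Si](C)(C)OCCO[Si](C)(C)C
Why: Silyl-triflate-catalysed ketalisation at low temperature should select the C4' carbonyl (flanked by CH and CH2) over the C1' carbonyl (flanked by the quaternary C6' and the methyl-bearing C2'), as in the mono-ketalisation of 4-oxoisophorone, and avoids hot acid.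

**Step 4**
Reactants: 7 (2Z)-3-methylpent-2-en-4-yn-1-ol
Product: 8 tert-butyl(dimethyl){[(2Z)-3-methylpent-2-en-4-yn-1-yl]oxy}silane
Conditions: TBSCl, imidazole, CH2Cl2, 0 °C to rt
Reagents that add atoms: tert-butyldimethylsilyl chloride, CC(C)(C)[Si](C)(C)Cl
Why: Standard silylation of a primary alcohol keeps the Z alkene and leaves the terminal alkyne as the only acidic site.

**Step 5**
Reactants: 6 methyl (7R)-7,9-dimethyl-8-oxo-1,4-dioxaspiro[4.5]dec-9-ene-7-carboxylate; 8 tert-butyl(dimethyl){[(2Z)-3-methylpent-2-en-4-yn-1-yl]oxy}silane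
Product: 9 methyl (7R,8S)-8-[(3Z)-5-{[tert-butyl(dimethyl)silyl]oxy}-3-methylpent-3-en-1-yn-1-yl]-8-hydroxy-7,9-dimethyl-1,4-dioxaspiro[4.5]dec-9-ene-7-carboxylate
Conditions: 8 (1.3 equiv), n-BuLi (1.3 equiv), THF, −78 °C; anhydrous CeCl3 (1.4 equiv), −78 °C; then 6, −78 to −50 °C; aq NH4Cl
Reagents that add atoms: none
Why: Chelation-controlled 1,2-addition of an alkynylcerium reagent: CeCl3 should bridge the C1' ketone and the C8' ester carbonyl so that the ester lies in the carbonyl plane and the C9' methyl is pseudoaxial, the acetylide then enters anti to that methyl and sets C1' with the chain cis to C8' and the hydroxyl trans to it, while the low basicity of the cerium reagent disfavours ester attack and retro-aldol ring opening.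

**Step 6**
Reactants: 9 methyl (7R,8S)-8-[(3Z)-5-{[tert-butyl(dimethyl)silyl]oxy}-3-methylpent-3-en-1-yn-1-yl]-8-hydroxy-7,9-dimethyl-1,4-dioxaspiro[4.5]dec-9-ene-7-carboxylate
Product: 10 (7S,8R)-8-[(1E,3Z)-5-{[tert-butyl(dimethyl)silyl]oxy}-3-methylpenta-1,3-dien-1-yl]-7-(hydroxymethyl)-7,9-dimethyl-1,4-dioxaspiro[4.5]dec-9-en-8-ol
Conditions: NaAlH2(OCH2CH2OMe)2 (Red-Al, 5 equiv), THF, 0 °C to rt; Rochelle salt work-up
Reagents that add atoms: none
Why: Hydride reduction takes the methyl ester to the primary C8' alcohol and, through the C1' alkoxide, effects directed trans-hydroalumination of the propargylic alkyne so that protonolysis leaves the 1E alkene, while the 3Z alkene, ketal and silyl ether stay intact (descriptors change by priority only).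

**Step 7**
Reactants: 11 3-hydroxy-3-methylpentanedioic acid
Product: 12 dimethyl 3-hydroxy-3-methylpentanedioate
Conditions: MeOH, H2SO4 (cat.), rt to 40 °C
Reagents that add atoms: methanol, CO
Why: Fischer esterification of both carboxyl groups under mild acid should leave the tertiary alcohol in place.

**Step 8**
Reactants: 12 dimethyl 3-hydroxy-3-methylpentanedioate
Product: 13 (3S)-3-hydroxy-5-methoxy-3-methyl-5-oxopentanoic acid
Conditions: pig liver esterase, phosphate buffer pH 8, rt; acidify to pH 2, extract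
Reagents that add atoms: water, O
Why: Enzymatic desymmetrisation (hydrolysis of one of two enantiotopic ester groups of a prochiral 3-substituted glutarate) should set the only stereocenter of this fragment as S.

**Step 9**
Reactants: 13 (3S)-3-hydroxy-5-methoxy-3-methyl-5-oxopentanoic acid
Product: 15 (3S)-5-methoxy-3-methyl-5-oxo-3-[(triethylsilyl)oxy]pentanoic acid, via bis-silylated silyl ester 14 (not isolated)
Conditions: TESOTf (2.3 equiv), 2,6-lutidine (3 equiv), CH2Cl2, 0 °C; then MeOH/H2O, rt
Reagents that add atoms: triethylsilyl trifluoromethanesulfonate, CC[Si](CC)(CC)OS(=O)(=O)C(F)(F)F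
Why: Silyl triflate silylates both the tertiary hydroxyl and the acid, and the labile silyl ester is then solvolysed selectively, which blocks the tertiary oxygen during carboxyl activation without touching the stereocenter.

**Step 10**
Reactants: 10 (7S,8R)-8-[(1E,3Z)-5-{[tert-butyl(dimethyl)silyl]oxy}-3-methylpenta-1,3-dien-1-yl]-7-(hydroxymethyl)-7,9-dimethyl-1,4-dioxaspiro[4.5]dec-9-en-8-ol; 15 (3S)-5-methoxy-3-methyl-5-oxo-3-[(triethylsilyl)oxy]pentanoic acid
Product: 16 {(7S,8R)-8-[(1E,3Z)-5-{[tert-butyl(dimethyl)silyl]oxy}-3-methylpenta-1,3-dien-1-yl]-8-hydroxy-7,9-dimethyl-1,4-dioxaspiro[4.5]dec-9-en-7-yl}methyl methyl (3R)-3-methyl-3-[(triethylsilyl)oxy]pentanedioate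
Conditions: EDC·HCl (1.5 equiv), DMAP (0.3 equiv), CH2Cl2, 0 °C to rt
Reagents that add atoms: none
Why: Steglich esterification should acylate only the primary C8' hydroxyl because the C1' hydroxyl is tertiary, and C4' is still a ketal so the free C8'–OH never meets an enone.

**Step 11**
Reactants: 16 {(7S,8R)-8-[(1E,3Z)-5-{[tert-butyl(dimethyl)silyl]oxy}-3-methylpenta-1,3-dien-1-yl]-8-hydroxy-7,9-dimethyl-1,4-dioxaspiro[4.5]dec-9-en-7-yl}methyl methyl (3R)-3-methyl-3-[(triethylsilyl)oxy]pentanedioate
Product: 17 {(1S,2R)-2-hydroxy-2-[(1E,3Z)-5-hydroxy-3-methylpenta-1,3-dien-1-yl]-1,3-dimethyl-5-oxocyclohex-3-en-1-yl}methyl methyl (3R)-3-hydroxy-3-methylpentanedioate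
Conditions: 1 M HCl, THF, rt, dark
Reagents that add atoms: water, O
Why: Dilute aqueous acid should hydrolyse the allylic dioxolane (restoring the C4' ketone in conjugation with C2'=C3'), the tertiary triethylsilyl ether and the primary allylic silyl ether together, and with C8'–O already acylated no intramolecular oxa-Michael addition to C2' is possible.

**Step 12**
Reactants: 17 {(1S,2R)-2-hydroxy-2-[(1E,3Z)-5-hydroxy-3-methylpenta-1,3-dien-1-yl]-1,3-dimethyl-5-oxocyclohex-3-en-1-yl}methyl methyl (3R)-3-hydroxy-3-methylpentanedioate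
Product: 18 {(1S,2R)-2-hydroxy-1,3-dimethyl-2-[(1E,3Z)-3-methyl-5-oxopenta-1,3-dien-1-yl]-5-oxocyclohex-3-en-1-yl}methyl methyl (3R)-3-hydroxy-3-methylpentanedioate
Conditions: activated MnO2 (20 equiv), CH2Cl2, rt, dark
Reagents that add atoms: none
Why: MnO2 oxidation is selective for the primary allylic alcohol, leaves both tertiary alcohols and the esters alone, and under neutral conditions should keep the Z geometry.

**Step 13**
Reactants: 18 {(1S,2R)-2-hydroxy-1,3-dimethyl-2-[(1E,3Z)-3-methyl-5-oxopenta-1,3-dien-1-yl]-5-oxocyclohex-3-en-1-yl}methyl methyl (3R)-3-hydroxy-3-methylpentanedioate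
Product: 19 (2Z,4E)-5-[(1R,6S)-1-hydroxy-6-({[(3R)-3-hydroxy-5-methoxy-3-methyl-5-oxopentanoyl]oxy}methyl)-2,6-dimethyl-4-oxocyclohex-2-en-1-yl]-3-methylpenta-2,4-dienoic acid
Conditions: NaClO2, NaH2PO4, 2-methyl-2-butene, t-BuOH/H2O, 0 °C to rt, dark
Reagents that add atoms: sodium chlorite, [Na+].[O-]Cl=O
Why: Pinnick oxidation converts the dienal into the acid under buffered conditions with a hypochlorite scavenger, so the alkenes, the enone, both esters and the tertiary alcohols should survive and no stereocenter is touched.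

**Compound list**

1 | methyl 2-methyl-3-oxopentanoate (racemic) | CCC(=O)C(C)C(=O)OC | starting material
2 | acrolein | C=CC=O | starting material
3 | methyl (2R)-2-methyl-3-oxo-2-(3-oxopropyl)pentanoate | COC(=O)[C@](C)(CCC=O)C(=O)CC | intermediate
4 | methyl (1R)-1,3-dimethyl-2-oxocyclohex-3-ene-1-carboxylate | COC(=O)[C@]1(C)CCC=C(C)C1=O | intermediate
5 | methyl (1R)-1,3-dimethyl-2,5-dioxocyclohex-3-ene-1-carboxylate | COC(=O)[C@]1(C)CC(=O)C=C(C)C1=O | intermediate
6 | methyl (7R)-7,9-dimethyl-8-oxo-1,4-dioxaspiro[4.5]dec-9-ene-7-carboxylate | COC(=O)[C@]1(C)CC2(OCCO2)C=C(C)C1=O | intermediate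
7 | (2Z)-3-methylpent-2-en-4-yn-1-ol | C#C/C(C)=C\CO | starting material
8 | tert-butyl(dimethyl){[(2Z)-3-methylpent-2-en-4-yn-1-yl]oxy}silane | C#C/C(C)=C\CO[Si](C)(C)C(C)(C)C | intermediate
9 | methyl (7R,8S)-8-[(3Z)-5-{[tert-butyl(dimethyl)silyl]oxy}-3-methylpent-3-en-1-yn-1-yl]-8-hydroxy-7,9-dimethyl-1,4-dioxaspiro[4.5]dec-9-ene-7-carboxylate | COC(=O)[C@]1(C)CC2(OCCO2)C=C(C)[C@]1(O)C#C/C(C)=C\CO[Si](C)(C)C(C)(C)C | intermediate
10 | (7S,8R)-8-[(1E,3Z)-5-{[tert-butyl(dimethyl)silyl]oxy}-3-methylpenta-1,3-dien-1-yl]-7-(hydroxymethyl)-7,9-dimethyl-1,4-dioxaspiro[4.5]dec-9-en-8-ol | OC[C@]1(C)CC2(OCCO2)C=C(C)[C@]1(O)/C=C/C(C)=C\CO[Si](C)(C)C(C)(C)C | intermediate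
11 | 3-hydroxy-3-methylpentanedioic acid (3-hydroxy-3-methylglutaric acid) | OC(=O)CC(C)(O)CC(=O)O | starting material
12 | dimethyl 3-hydroxy-3-methylpentanedioate | COC(=O)CC(C)(O)CC(=O)OC | intermediate
13 | (3S)-3-hydroxy-5-methoxy-3-methyl-5-oxopentanoic acid | COC(=O)C[C@@](C)(O)CC(=O)O | intermediate
14 | 1-methyl 5-(triethylsilyl) (3R)-3-methyl-3-[(triethylsilyl)oxy]pentanedioate (descriptor changed by priority only) | COC(=O)C[C@@](C)(O[Si](CC)(CC)CC)CC(=O)O[Si](CC)(CC)CC | intermediate
15 | (3S)-5-methoxy-3-methyl-5-oxo-3-[(triethylsilyl)oxy]pentanoic acid | COC(=O)C[C@@](C)(O[Si](CC)(CC)CC)CC(=O)O | intermediate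
16 | {(7S,8R)-8-[(1E,3Z)-5-{[tert-butyl(dimethyl)silyl]oxy}-3-methylpenta-1,3-dien-1-yl]-8-hydroxy-7,9-dimethyl-1,4-dioxaspiro[4.5]dec-9-en-7-yl}methyl methyl (3R)-3-methyl-3-[(triethylsilyl)oxy]pentanedioate | COC(=O)C[C@@](C)(O[Si](CC)(CC)CC)CC(=O)OC[C@]1(C)CC2(OCCO2)C=C(C)[C@]1(O)/C=C/C(C)=C\CO[Si](C)(C)C(C)(C)C | intermediate
17 | {(1S,2R)-2-hydroxy-2-[(1E,3Z)-5-hydroxy-3-methylpenta-1,3-dien-1-yl]-1,3-dimethyl-5-oxocyclohex-3-en-1-yl}methyl methyl (3R)-3-hydroxy-3-methylpentanedioate | COC(=O)C[C@@](C)(O)CC(=O)OC[C@]1(C)CC(=O)C=C(C)[C@]1(O)/C=C/C(C)=C\CO | intermediate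
18 | {(1S,2R)-2-hydroxy-1,3-dimethyl-2-[(1E,3Z)-3-methyl-5-oxopenta-1,3-dien-1-yl]-5-oxocyclohex-3-en-1-yl}methyl methyl (3R)-3-hydroxy-3-methylpentanedioate | COC(=O)C[C@@](C)(O)CC(=O)OC[C@]1(C)CC(=O)C=C(C)[C@]1(O)/C=C/C(C)=C\C=O | intermediate
19 | (2Z,4E)-5-[(1R,6S)-1-hydroxy-6-({[(3R)-3-hydroxy-5-methoxy-3-methyl-5-oxopentanoyl]oxy}methyl)-2,6-dimethyl-4-oxocyclohex-2-en-1-yl]-3-methylpenta-2,4-dienoic acid | COC(=O)C[C@@](C)(O)CC(=O)OC[C@]1(C)CC(=O)C=C(C)[C@]1(O)/C=C/C(C)=C\C(=O)O | target

**Totals and risks**

Total step count: 13. Longest linear sequence: 9 steps (1, 2, 3, 5, 6, 10, 11, 12, 13).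

Three steps most likely to fail:

Step 1. The small acyclic methyl ester may be poorly discriminated by the catalyst (low enantioselectivity), and acrolein may oligomerise or the keto aldehyde may self-condense before ring closure. Fallback, auxiliary-controlled alkylation in place of catalytic Michael addition, setting out from 1. Condensation of 1 with the required enantiomer of tert-butyl valinate (cat. p-TsOH, benzene, azeotropic removal of water) should give the chiral enamino ester F1. Deprotonation with lithium diisopropylamide and alkylation of the lithioenamine with allyl bromide at −78 °C should give the α-quaternary imine F2; the cosolvent regime (toluene with HMPA, or THF) is chosen together with the valinate enantiomer for the R sense. Mild aqueous acid hydrolysis releases the auxiliary and gives the allyl keto ester F3. Aldehyde-selective Wacker oxidation of the terminal alkene (PdCl2(PhCN)2, CuCl2, AgNO2, O2, t-BuOH/MeNO2) should give keto aldehyde 3. The fallback comes back to the route at 3, which is cyclised to 4 with p-TsOH as in the second stage of step 1.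

Step 5. The addition may suffer poor facial selectivity at C1', competing attack on the ester, or retro-aldol opening of the β-alkoxy ester. Fallback, the directing group is changed from a chelated ester to a metal alkoxide and the ester is removed first, setting out from 6. LiAlH4 (THF, 0 °C) should reduce ester and ketone to the diol F4 (both C8 epimers, the center is erased next). MnO2 should re-oxidise only the allylic secondary alcohol to the hydroxy enone F5. F5 is then added at −78 °C to 2.3 equivalents of the alkynylcerium reagent made from 8 as in step 5. The first equivalent forms the C8'–O–CeCl2 alkoxide, which holds the metal on the C8' face, and the second should add from that face to give the alkynyl diol F6. Red-Al reduction of F6 (conditions of step 6) gives 10, where the fallback comes back to the route.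

Step 2. The oxidation may stall, over-oxidise, or attack the C7' methyl or the electron-poor alkene. Fallback, two polar steps in place of the radical peroxide oxidation, setting out from 4. Wohl–Ziegler bromination (NBS, cat. AIBN, PhCF3, 80 °C) at the ring allylic CH2 should give the γ-bromo enone F7 (C5 epimers). Kornblum oxidation (DMSO, NaHCO3, 60 °C) should convert the allylic bromide into the C4' ketone, which is 5, where the fallback comes back to the route.

**Further compounds**

F1 | step 1 | methyl (2Z)-3-[(1-tert-butoxy-3-methyl-1-oxobutan-2-yl)amino]-2-methylpent-2-enoate (one enantiomer; valinate stereocenter left unspecified in the SMILES of F1 and F2) | CC/C(NC(C(C)C)C(=O)OC(C)(C)C)=C(\C)C(=O)OC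
F2 | step 1 | methyl (2R)-3-[(1-tert-butoxy-3-methyl-1-oxobutan-2-yl)imino]-2-methyl-2-(prop-2-en-1-yl)pentanoate | CCC(=NC(C(C)C)C(=O)OC(C)(C)C)[C@@](C)(CC=C)C(=O)OC
F3 | step 1 | methyl (2R)-2-methyl-3-oxo-2-(prop-2-en-1-yl)pentanoate | COC(=O)[C@](C)(CC=C)C(=O)CC
F4 | step 5 | (7S)-7-(hydroxymethyl)-7,9-dimethyl-1,4-dioxaspiro[4.5]dec-9-en-8-ol (both C8 epimers) | OC[C@]1(C)CC2(OCCO2)C=C(C)C1O
F5 | step 5 | (7S)-7-(hydroxymethyl)-7,9-dimethyl-1,4-dioxaspiro[4.5]dec-9-en-8-one | OC[C@]1(C)CC2(OCCO2)C=C(C)C1=O
F6 | step 5 | (7S,8S)-8-[(3Z)-5-{[tert-butyl(dimethyl)silyl]oxy}-3-methylpent-3-en-1-yn-1-yl]-7-(hydroxymethyl)-7,9-dimethyl-1,4-dioxaspiro[4.5]dec-9-en-8-ol | OC[C@]1(C)CC2(OCCO2)C=C(C)[C@]1(O)C#C/C(C)=C\CO[Si](C)(C)C(C)(C)C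
F7 | step 2 | methyl (1R)-5-bromo-1,3-dimethyl-2-oxocyclohex-3-ene-1-carboxylate (C5 epimers) | COC(=O)[C@]1(C)CC(Br)C=C(C)C1=O
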